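## The problem

Compound 24 is 3β-bromo-8α,15:13,14-diepoxylabdane. It is a trans-decalin (rings A and B) whose 8α-oxygen and C9 side chain are joined through C11, C12, C13, C14 and C15 into an eight-membered cyclic ether (ring C) carrying a cis-fused 13,14-epoxide. Seven stereocentres must be set: C3, C5, C8, C9 and C10 on the decalin, C13 and C14 on ring C.

C5, C10, C9 and C8 are contiguous around ring B, so one ring-forming event can fix them relative to each other. C3 is insulated from them by C4, but its bromine is equatorial, so a thermodynamically controlled step can set it. C13 and C14 are remote and can only be controlled through the shape that the trans ring fusion imposes on ring C, or by a reagent.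

C4, C10 and the carbinol carbon C8 are fully substituted. Bonds made to C10 and C8, and any O-alkylation at C8, are therefore sterically demanding.

Three groups limit the chemistry. The secondary neopentyl bromide at C3 cannot be made by substitution without elimination or methyl migration, and it is lost on palladium hydrogenation. The trisubstituted epoxide beside an ether oxygen is acid-labile. The tertiary C8–O bond is prone to β-elimination while C11 is a carbonyl.

The enabling feature is ring B itself. Read as C5–C6–C7–C8–C9–C10, with oxygen on C8 and the one-carbon branch C11 on C9, it is the retron of a Diels–Alder reaction. The diene is C5=C6–C7=C8 with oxygen at its terminus, the dienophile is C9=C10 activated by a formyl group at C11, and C1–C4 of ring A are the tether that makes the cycloaddition intramolecular.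

## Retrosynthesis

**24 to 23 (C2–H and C3–H).** The equatorial bromide is traced to the alkenyl bromide 23 by formal removal of H2 across C2–C3. Substitution at the neopentyl C3 with inversion is not credible. Hydrogen-atom transfer to C2 followed by axial hydrogen delivery to the C3 radical places bromine equatorial. The step is put last because every other alkene of the route would compete for the hydrogen atom, whereas an epoxide tolerates the neutral radical conditions. The forward reaction must reduce the C=C bond without touching C–Br or the epoxide.

**23 to 22 (the two epoxide C–O bonds).** The precursor is the Z-oxocene 22. The trans fusion leaves ring C one comfortable fold, with C15 anti to the C8 methyl group and the alkene tucked under the α-face of the C8–C9 bond. Its inner face is then covered by H-9 and ring B, and attack from the open face corresponds to (13R,14S). Setting the epoxide before ring closure would avoid this reliance on shape but would carry a vinyl epoxide through the ring-forming step. The precursor has two stereocentres fewer. The oxidant must prefer the electron-rich ring alkene to the alkenyl bromide.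

**22 to 21 to 19 to 18 (C13=C14, O–C15, O–Si).** Ring C is opened at C13=C14 by ring-closing metathesis of allyl ether 21. The ether is disconnected at O–C15 to tertiary alcohol 19 and allyl bromide, and 19 comes from silyl ether 18. Closing the ring at O–C15 instead would be an eight-membered Williamson reaction of a hindered alkoxide. Closing at C11=C12 would leave an alkene to be reduced beside the epoxide. The two arms of 21 are trans-diequatorial on ring B, which favours cyclisation. The forward steps require allylation of a hindered tertiary alkoxide and metathesis to a trisubstituted alkene in a medium ring.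

**18 to 17 to 15 (C3–Br, C3–O).** The alkenyl bromide comes from enol triflate 17 by nickel-catalysed halide exchange, and 17 from ketone 15. The ketone can enolise only toward C2, so the position of the double bond is fixed. The hydrazone–halogen route to alkenyl bromides passes through cationic species beside the quaternary C4 and is avoided. The terminal alkene and the silyl ether must survive both steps.

**15 to 14 to 13 to 12 (C13=CH2, saturation of C6=C7 and C11=C12, C11=C12).** The 3-methylbut-3-enyl chain of 15 is traced through diketone 14 and dienone 13 to aldehyde 12. The formyl group that the cycloaddition needs is used directly as the handle for the side chain. A stabilised ylide ignores the C3 ketone, and one hydrogenation removes both the ring B alkene and the side-chain alkene before any halogen or terminal alkene is present. Allyl-metal addition to C11 followed by deoxygenation would be longer and would also attack the C3 ketone. The methylenation must distinguish the methyl ketone from the hindered C3 ketone.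

**12 to 11 (C5–C10 and C8–C9, the key cut).** Both ring B bonds that end on fully substituted carbons are cut at once, which opens rings A and B and removes four stereocentres. The precursor 11 is an achiral chain holding an E-enal, a tether with a ketone and a gem-dimethyl group, and an (E,Z)-silyl dienol ether. Cutting only C9–C10 (radical closure) or building the decalin by cationic polyene cyclisation would leave the oxygen on C8 or the absolute configuration to separate operations. The forward reaction must find the endo, trans-fused transition state on one enantioface despite two congested termini.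

**11 to 10 to 8 + 9 (O–Si, then the C8=C9 bond of the chain).** The dienol ether is traced to the β,γ-unsaturated methyl ketone 10, whose doubly activated methylene guarantees the conjugated enol ether. Ketone 10 is cut at its disubstituted alkene into the vinyl ketone 8 and pent-4-en-2-one 9 (cross-metathesis). An olefination route to the same diene lacks a stabilised four-carbon ylide, and aldol routes give an enone one carbon short. The forward steps require an E-selective metathesis at a neopentyl vinyl group and enolisation of one carbonyl out of three.

**8 to 7 to 6 to 3 + 4, and 3 to 1.** Keto enal 8 comes from diol 7 by double oxidation, 7 from acetate 6, and 6 from aldehyde 3 and prenyl bromide 4 by γ-selective allylation. That allylation forms the C–C bond to the gem-dimethyl carbon and leaves the vinyl group. Aldehyde 3 is the ozonolysis product of geranyl acetate 1. Geranyl acetate supplies the E-trisubstituted alkene, which later becomes the cis relation of the C10 methyl and C9 formyl groups, as a single isomer, and it already carries the allylic oxygen. Olefination of a methyl ketone would give E/Z mixtures and an ester to be adjusted in the presence of ketones.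

## Roads not taken

**Alternative 1:** ring C is cut at O–C15. The diazo ketone 3β-bromo-15-diazo-8α-hydroxylabd-13(16)-en-14-one A2 would be decomposed with Rh2(OAc)4, and the carbenoid would insert into the 8α-O–H bond to give 3β-bromo-8α,15-epoxylabd-13(16)-en-14-one A1.
- Merit: O–H insertion forms a bond to a hindered tertiary hydroxyl without deprotonating it, and ring and ether arise in one step. In this respect it is better than the base-mediated allylation of the chosen plan.
- Weak points: an eight-membered closure must outrun 1,5-C–H insertion at C11 (a cyclopentanone) and reactions of the diazo enone itself. A1 then needs several steps, with two new stereocentres, to turn the methylene ketone into the 13-methyl-13,14-epoxide. A2 presupposes the complete bromo-decalin.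
- Comparison: the chosen plan sets against it the smallest reactive electrophile (allyl bromide) for the hindered oxygen and a ring closure that leaves exactly the alkene the epoxide needs.

**Alternative 2:** ring B is cut at C9–C10. Fe(acac)3 and PhSiH3 would transfer a hydrogen atom to the exocyclic methylene of the seco-enoate A4 (methyl (E)-3β-bromo-8-hydroxy-9,10-seco-13,14,15,16-tetranorlabda-9(11),10(20)-dien-12-oate). The tertiary C10 radical would add 6-exo to C9 to give methyl 3β-bromo-8α-hydroxy-13,14,15,16-tetranorlabdan-12-oate A3.
- Merit: the conditions tolerate the secondary bromide and the free tertiary alcohol, so bromine can be present from the start and never has to be introduced late. This is an advantage over the chosen plan.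
- Weak points: A4 already needs three mutually remote stereocentres (C3, C5 and the C8 carbinol on a flexible chain). The acceptor carbon C9 sits beside the fully substituted C8, so addition is slow and simple reduction of the radical competes. The C9/C10 outcome depends on chain folding. A3 still lacks C13–C15, ring C and the epoxide.
- Comparison: the chosen plan sets four contiguous centres in one catalyst-controlled event from an achiral chain and introduces bromine by a late, thermodynamically controlled step.

**Alternative 3:** ring C is cut at C11=C12. The second-generation Grubbs catalyst would join the C9 vinyl group and the vinyl group on the epoxide carbon of A6 (3β-bromo-8α-{[(2S,3R)-3-ethenyl-3-methyloxiran-2-yl]methoxy}-12,13,14,15,16-pentanorlabd-11-ene) to give the 11,12-didehydro compound A5. Diimide would then saturate C11=C12.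
- Merit: C13 and C14 are set by a reagent before the ring exists, and the metathesis forms a disubstituted alkene. Both points are better than in the chosen plan.
- Weak points: the hindered C8 alkoxide must be alkylated by an epoxy-alkyl electrophile, where epoxide opening competes. A vinyl epoxide must survive the ruthenium alkylidene. Diimide must reduce an alkene flanked by the quaternary epoxide carbon. The bromo-decalin with all five stereocentres is again presupposed.
- Comparison: the chosen plan keeps the epoxide out of every step but the last two, relies on the single accessible fold of ring C for facial control, and holds a halohydrin detour in reserve.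

Key step: step 7

Assumption: the facial preference of the oxazaborolidinium salt known for 2-substituted acroleins (formyl C–H···O binding, diene approach anti to the stacked aryl group) is taken to hold for the 3,3-disubstituted enal of 11. This assigns the (R)-configured catalyst; the (S)-antipode would be used if the sense proves opposite.

## Route

Step 1
Reactants: 1 geranyl acetate [(2E)-3,7-dimethylocta-2,6-dien-1-yl acetate]
Product: 3 (2E)-3-methyl-6-oxohex-2-en-1-yl acetate, via (2E)-5-(5,5-dimethyl-1,2,4-trioxolan-3-yl)-3-methylpent-2-en-1-yl acetate 2 (not isolated)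
Conditions: O3 (1 equiv), CH2Cl2, −78 °C; then Me2S, −78 °C to rt
Reagents that add atoms: ozone, [O-][O+]=O
Why: Ozonolysis with reductive work-up; the 6,7-alkene is the more electron-rich one because the 2,3-alkene is deactivated by the allylic acetate, so one equivalent of ozone should cleave it selectively and leave the E-alkene intact.

Step 2
Reactants: 3 (2E)-3-methyl-6-oxohex-2-en-1-yl acetate; 4 1-bromo-3-methylbut-2-ene (prenyl bromide)
Product: 6 (2E)-6-hydroxy-3,7,7-trimethylnona-2,8-dien-1-yl acetate (racemic at C6), via (3-methylbut-2-en-1-yl)zinc bromide 5 (not isolated)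
Conditions: Zn dust, THF/sat. aq. NH4Cl, 0 °C to rt
Reagents that add atoms: none
Why: Barbier allylation; the prenylzinc species reacts through its γ-carbon (SE2′, cyclic transition state) to give the α,α-dimethyl homoallylic alcohol and does not attack the acetate; the new carbinol centre is racemic and is erased in step 4.

Step 3
Reactants: 6 (2E)-6-hydroxy-3,7,7-trimethylnona-2,8-dien-1-yl acetate
Product: 7 (2E)-3,7,7-trimethylnona-2,8-diene-1,6-diol (racemic at C6)
Conditions: K2CO3 (cat.), MeOH, rt
Reagents that add atoms: none
Why: Base-catalysed transesterification of a primary allylic acetate; nothing else in the molecule is base-sensitive.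

Step 4
Reactants: 7 (2E)-3,7,7-trimethylnona-2,8-diene-1,6-diol
Product: 8 (2E)-3,7,7-trimethyl-6-oxonona-2,8-dienal
Conditions: Dess–Martin periodinane (2.5 equiv), NaHCO3, CH2Cl2, 0 °C to rt
Reagents that add atoms: none
Why: Dess–Martin oxidation of both alcohols in one operation, the allylic alcohol to the E-enal and the neopentyl carbinol to the ketone; the buffer should prevent E/Z drift and the racemic centre disappears.

Step 5
Reactants: 8 (2E)-3,7,7-trimethyl-6-oxonona-2,8-dienal; 9 pent-4-en-2-one
Product: 10 (2E,8E)-3,7,7-trimethyl-6,11-dioxododeca-2,8-dienal
Conditions: second-generation Hoveyda–Grubbs catalyst [(H2IMes)Cl2Ru=CH(C6H4-2-OiPr)] (5 mol%), 9 (5 equiv), 1,4-benzoquinone (10 mol%), CH2Cl2, 40 °C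
Reagents that add atoms: none
Why: Olefin cross-metathesis; the vinyl group on the quaternary carbon does not homodimerise and should couple with the excess unhindered partner to the E-alkene, the trisubstituted electron-poor enal alkene is inert, and benzoquinone suppresses double-bond migration into conjugation.

Step 6
Reactants: 10 (2E,8E)-3,7,7-trimethyl-6,11-dioxododeca-2,8-dienal
Product: 11 (2E,8E,10Z)-11-(tert-butyldimethylsilyloxy)-3,7,7-trimethyl-6-oxododeca-2,8,10-trienal
Conditions: TBSOTf (1.1 equiv), Et3N (2 equiv), CH2Cl2, −78 °C
Reagents that add atoms: tert-butyldimethylsilyl trifluoromethanesulfonate, CC(C)(C)[Si](C)(C)OS(=O)(=O)C(F)(F)F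
Why: Soft enolisation; O-silylation and loss of a proton from the doubly activated C10 methylene should give the conjugated dienol ether with the silyloxy group cis to the vinyl residue (the usual preference for R–CH=C(OSi)CH3), while the hindered C6 ketone and the γ-positions of the enal enolise more slowly at −78 °C with a small excess of reagent.

Step 7
Reactants: 11 (2E,8E,10Z)-11-(tert-butyldimethylsilyloxy)-3,7,7-trimethyl-6-oxododeca-2,8,10-trienal
Product: 12 8α-(tert-butyldimethylsilyloxy)-3-oxodrim-6-en-11-al [(1R,2R,4aR,8aS)-2-(tert-butyldimethylsilyloxy)-2,5,5,8a-tetramethyl-6-oxo-1,2,4a,5,6,7,8,8a-octahydronaphthalene-1-carbaldehyde]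
Conditions: (R)-3,3-diphenyl-1-(2-methylphenyl)tetrahydro-1H,3H-pyrrolo[1,2-c][1,3,2]oxazaborole·HNTf2 (20 mol%, pre-formed with 0.9 equiv HNTf2 per boron), CH2Cl2, −78 to −20 °C
Reagents that add atoms: none
Why: The cationic boron binds the formyl oxygen and lowers the enal LUMO; the C5 terminus of the 1-silyloxydiene (largest HOMO coefficient) attacks the β-carbon C10 while C8–C9 closes in the same asynchronous [4+2] event. The closest known reaction type is the oxazaborolidinium-catalysed intramolecular Diels–Alder reaction of 1,7,9-decatrienals to trans-fused bicycles, together with additions of silyloxydienes to enals under the same catalysts. Ring B is the cyclohexene of the cycloaddition itself, and ring A closes in the 6-exo sense through the four-atom tether C1–C4, folded as a chair and helped by the gem-dialkyl effect of C4. C10 and C9 follow from suprafacial addition to the E-enal, which puts the C10 methyl and the C9 formyl group cis (both β). C5 follows from the E-geometry of C5=C6 and the formyl-endo, tether-anti transition state favoured under Lewis acid, which gives H-5 trans to the C10 methyl and thus the trans ring fusion. C8 follows from the Z-dienol ether, whose inside silyloxy group ends α (cis to H-5) and whose outside methyl ends β (cis to the formyl group). The absolute sense comes from the catalyst, whose aryl group shields one face of the s-trans enal so that the diene adds to the Si face of C9. The step needs endo over exo selectivity, γ- over α-attack of the dienol ether (secured by the tether length) and survival of the silyl dienol ether (secured by leaving no free acid); the minor E-dienol ether, with methyl inside, should react far more slowly.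

Step 8
Reactants: 12 8α-(tert-butyldimethylsilyloxy)-3-oxodrim-6-en-11-al
Product: 13 (11E)-8α-(tert-butyldimethylsilyloxy)-14,15-dinorlabda-6,11-diene-3,13-dione
Conditions: Ph3P=CHC(O)CH3 (2 equiv), toluene, 90 °C
Reagents that add atoms: 1-(triphenylphosphoranylidene)propan-2-one, CC(=O)C=P(c1ccccc1)(c1ccccc1)c1ccccc1
Why: Wittig olefination with a stabilised ylide, which should give the E-enone and leave the C3 ketone alone; the weakly basic ylide should not epimerise C9 or eliminate the β-silyloxy group.

Step 9
Reactants: 13 (11E)-8α-(tert-butyldimethylsilyloxy)-14,15-dinorlabda-6,11-diene-3,13-dione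
Product: 14 8α-(tert-butyldimethylsilyloxy)-14,15-dinorlabdane-3,13-dione
Conditions: H2 (1 atm), Pd/C, EtOAc, rt
Reagents that add atoms: none
Why: Heterogeneous catalytic hydrogenation saturates the conjugated C11=C12 and the cis-disubstituted C6=C7 from the open α-face; all four carbons become CH2, so no stereocentre arises, and the ketones and the tertiary silyl ether persist in a neutral solvent.

Step 10
Reactants: 14 8α-(tert-butyldimethylsilyloxy)-14,15-dinorlabdane-3,13-dione
Product: 15 8α-(tert-butyldimethylsilyloxy)-15-norlabd-13-en-3-one (3-methylbut-3-enyl chain on C9)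
Conditions: Ph3PCH3Br (1.3 equiv), KOtBu (1.2 equiv), THF, 0 °C
Reagents that add atoms: methyltriphenylphosphonium bromide, C[P+](c1ccccc1)(c1ccccc1)c1ccccc1.[Br-]
Why: Wittig methylenation; the unhindered methyl ketone should react at 0 °C, whereas the C3 ketone beside the quaternary C4 is much slower toward the ylide, so limited reagent leaves it untouched.

Step 11
Reactants: 15 8α-(tert-butyldimethylsilyloxy)-15-norlabd-13-en-3-one
Product: 17 8α-(tert-butyldimethylsilyloxy)-15-norlabda-2,13-dien-3-yl trifluoromethanesulfonate, via potassium 8α-(tert-butyldimethylsilyloxy)-15-norlabda-2,13-dien-3-olate 16 (not isolated)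
Conditions: KN(SiMe3)2 (1.2 equiv), THF, −78 °C; PhNTf2 (1.3 equiv), −78 to 0 °C
Reagents that add atoms: N-phenylbis(trifluoromethanesulfonimide), O=S(=O)(N(c1ccccc1)S(=O)(=O)C(F)(F)F)C(F)(F)F
Why: Enolate O-sulfonylation; C2 is the only enolisable position of the C3 ketone, so the enol triflate forms with the double bond at C2=C3.

Step 12
Reactants: 17 8α-(tert-butyldimethylsilyloxy)-15-norlabda-2,13-dien-3-yl trifluoromethanesulfonate
Product: 18 3-bromo-8α-(tert-butyldimethylsilyloxy)-15-norlabda-2,13-diene
Conditions: Ni(cod)2 (10 mol%), LiBr (2 equiv), DMA/THF (1:3), rt
Reagents that add atoms: lithium bromide, [Li+].[Br-]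
Why: Nickel-catalysed halide exchange of an enol triflate (oxidative addition of zerovalent nickel into C–OTf, triflate/bromide exchange, reductive elimination); the isolated alkene and the silyl ether are spectators under these mild conditions.

Step 13
Reactants: 18 3-bromo-8α-(tert-butyldimethylsilyloxy)-15-norlabda-2,13-diene
Product: 19 3-bromo-15-norlabda-2,13-dien-8α-ol
Conditions: Bu4NF (3 equiv), THF, 50 °C
Reagents that add atoms: none
Why: Fluoride-mediated cleavage of the tertiary silyl ether, warmed because of hindrance; the alkenyl bromide and the alkene are inert to fluoride.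

Step 14
Reactants: 19 3-bromo-15-norlabda-2,13-dien-8α-ol
Product: 21 8α-(allyloxy)-3-bromo-15-norlabda-2,13-diene, via potassium 3-bromo-15-norlabda-2,13-dien-8α-olate 20 (not isolated)
Conditions: KH (3 equiv), THF, 0 °C; allyl bromide (5 equiv), Bu4NI (cat.), 0 °C to rt
Reagents that add atoms: allyl bromide, C=CCBr
Why: Williamson etherification; KH forms the hindered tertiary alkoxide irreversibly, and the small, reactive allyl bromide (with iodide catalysis) is an electrophile such an alkoxide can capture; no base-sensitive group is present.

Step 15
Reactants: 21 8α-(allyloxy)-3-bromo-15-norlabda-2,13-diene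
Product: 22 (13Z)-3-bromo-8α,15-epoxylabda-2,13-diene
Conditions: second-generation Grubbs catalyst [(H2IMes)(PCy3)Cl2Ru=CHPh] (10 mol%), CH2Cl2 (2 mM), 40 °C
Reagents that add atoms: none
Why: Ring-closing metathesis; ruthenium loads on the allyl ether and closes onto the 1,1-disubstituted alkene, the two arms are held gauche as trans-diequatorial substituents of ring B, the eight-membered ring can hold only the Z-alkene, and the hindered alkenyl bromide does not take part.

Step 16
Reactants: 22 (13Z)-3-bromo-8α,15-epoxylabda-2,13-diene
Product: 23 (13R,14S)-3-bromo-8α,15:13,14-diepoxylabd-2-ene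
Conditions: dimethyldioxirane (1.2 equiv), acetone, −20 °C
Reagents that add atoms: dimethyldioxirane, CC1(C)OO1
Why: Concerted syn epoxidation by a dioxirane, selective for the electron-rich trisubstituted ring alkene over the electron-poor alkenyl bromide; in the fold of ring C with C15 anti to the C8 methyl group the inner alkene face is covered by H-9 and ring B, so attack on the open face should give the (13R,14S)-epoxide.

Step 17
Reactants: 23 (13R,14S)-3-bromo-8α,15:13,14-diepoxylabd-2-ene
Product: 24 (3S,5R,8R,9R,10S,13R,14S)-3-bromo-8,15:13,14-diepoxylabdane (3β-bromo-8α,15:13,14-diepoxylabdane, the target)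
Conditions: Mn(dpm)3 (10 mol%), PhSiH3 (2 equiv), t-BuOOH (1.5 equiv), i-PrOH, rt
Reagents that add atoms: none
Why: Metal-hydride hydrogen-atom-transfer hydrogenation of a haloalkene; the hydrogen atom adds to C2 to give the bromine-stabilised C3 radical, which takes its second hydrogen along the axial α-direction away from the C4 methyl groups, so bromine ends equatorial (3β, 3S); the neutral conditions should spare the epoxide and avoid the C–Br hydrogenolysis seen with palladium.

## Compound list

1 | geranyl acetate, (2E)-3,7-dimethylocta-2,6-dien-1-yl acetate | CC(C)=CCC/C(C)=C/COC(C)=O | starting material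
2 | (2E)-5-(5,5-dimethyl-1,2,4-trioxolan-3-yl)-3-methylpent-2-en-1-yl acetate (racemic ozonide) | CC(=O)OC/C=C(\C)CCC1OOC(C)(C)O1 | intermediate
3 | (2E)-3-methyl-6-oxohex-2-en-1-yl acetate | CC(=O)OC/C=C(\C)CCC=O | intermediate
4 | 1-bromo-3-methylbut-2-ene (prenyl bromide) | CC(C)=CCBr | starting material
5 | (3-methylbut-2-en-1-yl)zinc bromide | CC(C)=CC[Zn]Br | intermediate
6 | (2E)-6-hydroxy-3,7,7-trimethylnona-2,8-dien-1-yl acetate (racemic) | CC(=O)OC/C=C(\C)CCC(O)C(C)(C)C=C | intermediate
7 | (2E)-3,7,7-trimethylnona-2,8-diene-1,6-diol (racemic) | OC/C=C(\C)CCC(O)C(C)(C)C=C | intermediate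
8 | (2E)-3,7,7-trimethyl-6-oxonona-2,8-dienal | O=C/C=C(\C)CCC(=O)C(C)(C)C=C | intermediate
9 | pent-4-en-2-one | CC(=O)CC=C | starting material
10 | (2E,8E)-3,7,7-trimethyl-6,11-dioxododeca-2,8-dienal | O=C/C=C(\C)CCC(=O)C(C)(C)/C=C/CC(C)=O | intermediate
11 | (2E,8E,10Z)-11-(tert-butyldimethylsilyloxy)-3,7,7-trimethyl-6-oxododeca-2,8,10-trienal | O=C/C=C(\C)CCC(=O)C(C)(C)/C=C/C=C(/C)O[Si](C)(C)C(C)(C)C | intermediate
12 | 8α-(tert-butyldimethylsilyloxy)-3-oxodrim-6-en-11-al | CC1(C)C(=O)CC[C@]2(C)[C@@H](C=O)[C@](C)(O[Si](C)(C)C(C)(C)C)C=C[C@@H]12 | intermediate
13 | (11E)-8α-(tert-butyldimethylsilyloxy)-14,15-dinorlabda-6,11-diene-3,13-dione | CC1(C)C(=O)CC[C@]2(C)[C@@H](/C=C/C(C)=O)[C@](C)(O[Si](C)(C)C(C)(C)C)C=C[C@@H]12 | intermediate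
14 | 8α-(tert-butyldimethylsilyloxy)-14,15-dinorlabdane-3,13-dione | CC1(C)C(=O)CC[C@]2(C)[C@@H](CCC(C)=O)[C@](C)(O[Si](C)(C)C(C)(C)C)CC[C@@H]12 | intermediate
15 | 8α-(tert-butyldimethylsilyloxy)-15-norlabd-13-en-3-one | CC1(C)C(=O)CC[C@]2(C)[C@@H](CCC(C)=C)[C@](C)(O[Si](C)(C)C(C)(C)C)CC[C@@H]12 | intermediate
16 | potassium 8α-(tert-butyldimethylsilyloxy)-15-norlabda-2,13-dien-3-olate | CC1(C)C([O-])=CC[C@]2(C)[C@@H](CCC(C)=C)[C@](C)(O[Si](C)(C)C(C)(C)C)CC[C@@H]12.[K+] | intermediate
17 | 8α-(tert-butyldimethylsilyloxy)-15-norlabda-2,13-dien-3-yl trifluoromethanesulfonate | CC1(C)C(OS(=O)(=O)C(F)(F)F)=CC[C@]2(C)[C@@H](CCC(C)=C)[C@](C)(O[Si](C)(C)C(C)(C)C)CC[C@@H]12 | intermediate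
18 | 3-bromo-8α-(tert-butyldimethylsilyloxy)-15-norlabda-2,13-diene | CC1(C)C(Br)=CC[C@]2(C)[C@@H](CCC(C)=C)[C@](C)(O[Si](C)(C)C(C)(C)C)CC[C@@H]12 | intermediate
19 | 3-bromo-15-norlabda-2,13-dien-8α-ol | CC1(C)C(Br)=CC[C@]2(C)[C@@H](CCC(C)=C)[C@](C)(O)CC[C@@H]12 | intermediate
20 | potassium 3-bromo-15-norlabda-2,13-dien-8α-olate | CC1(C)C(Br)=CC[C@]2(C)[C@@H](CCC(C)=C)[C@](C)([O-])CC[C@@H]12.[K+] | intermediate
21 | 8α-(allyloxy)-3-bromo-15-norlabda-2,13-diene | CC1(C)C(Br)=CC[C@]2(C)[C@@H](CCC(C)=C)[C@](C)(OCC=C)CC[C@@H]12 | intermediate
22 | (13Z)-3-bromo-8α,15-epoxylabda-2,13-diene | CC1(C)C(Br)=CC[C@]2(C)[C@H]3CC/C(C)=C\CO[C@]3(C)CC[C@@H]12 | intermediate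
23 | (13R,14S)-3-bromo-8α,15:13,14-diepoxylabd-2-ene | CC1(C)C(Br)=CC[C@]2(C)[C@H]3CC[C@@]4(C)O[C@H]4CO[C@]3(C)CC[C@@H]12 | intermediate
24 | (3S,5R,8R,9R,10S,13R,14S)-3-bromo-8,15:13,14-diepoxylabdane (CNP0311742.2) | CC1(C)[C@@H](Br)CC[C@]2(C)[C@H]3CC[C@@]4(C)O[C@H]4CO[C@]3(C)CC[C@@H]12 | target

## Step count and least certain steps

Total step count: 17. Longest linear sequence: 17 steps, from geranyl acetate 1.

**Step 7 (key step).** The most likely failures are no bond formation between the two congested termini, protodesilylation of the dienol ether by the acidic catalyst, or arrest after the first bond with loss of the concerted transfer of geometry. Enantioface discrimination could also be weaker than for simpler enals, because the ketone competes for boron and the enal carries two β-substituents.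

**Step 5.** Ruthenium hydride species may move the β,γ-double bond of 9 or of 10 into conjugation, and slow turnover at the neopentyl vinyl group may leave mainly partner homodimer. The fallback carries the future ketone at the alcohol oxidation level. Cross-metathesis of 8 with pent-4-en-2-ol under the same catalyst would give (2E,8E)-11-hydroxy-3,7,7-trimethyl-6-oxododeca-2,8-dienal F1, which cannot isomerise into conjugation. Buffered Dess–Martin oxidation of F1 returns to 10.

**Step 6.** Enolisation may not be selective: the enal can lose a γ-proton to a silyloxytriene, the C6 ketone can enolise, and the silyl triflate can trigger a premature, racemic cyclisation. Part of the enol ether may also form with the wrong geometry. The fallback keeps the aldehyde masked as its allylic acetate during silylation and sets out from 6.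
- Dess–Martin oxidation gives (2E)-3,7,7-trimethyl-6-oxonona-2,8-dien-1-yl acetate F2.
- Cross-metathesis with 9 gives (2E,8E)-3,7,7-trimethyl-6,11-dioxododeca-2,8-dien-1-yl acetate F3. Ring closure between the two alkenes of F2 is the risk there, countered by the excess partner.
- TBSOTf/Et3N gives (2E,8E,10Z)-11-(tert-butyldimethylsilyloxy)-3,7,7-trimethyl-6-oxododeca-2,8,10-trien-1-yl acetate F4.
- K2CO3 in methanol at 0 °C gives (2E,8E,10Z)-11-(tert-butyldimethylsilyloxy)-1-hydroxy-3,7,7-trimethyldodeca-2,8,10-trien-6-one F5.
- MnO2 in CH2Cl2 oxidises the allylic alcohol and returns to 11.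

**Step 17.** Bromine may be lost (reduction of the C–Br bond, or elimination after hydrogen-atom transfer to the wrong carbon), conversion of the hindered haloalkene may be incomplete, or part of the C3 radical may be quenched from the equatorial side. The fallback replaces radical hydrogen transfer by two-electron syn-hydrogenation on a cationic iridium centre ([Ir(cod)(PCy3)(py)]PF6, H2, CH2Cl2). It converts 23 directly into 24 by adding hydrogen to the less hindered α-face of C2=C3, which again leaves bromine β. No new compound is made.

**Step 16.** Ring C may react through a different fold than the one assumed, so that oxygen is delivered to the other face or to both. The fallback uses a halohydrin to invert the facial outcome and sets out from 22. N-bromosuccinimide in aqueous acetone would place bromine on the face the dioxirane prefers, and water would open the bromonium ion at the tertiary C13 from the opposite side. This gives (13R,14R)-3,14-dibromo-8α,15-epoxylabd-2-en-13-ol F6. K2CO3 in methanol then closes the epoxide with inversion at C14 and returns to 23.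

## Further compounds

F1 | step 5 | (2E,8E)-11-hydroxy-3,7,7-trimethyl-6-oxododeca-2,8-dienal (racemic) | O=C/C=C(\C)CCC(=O)C(C)(C)/C=C/CC(C)O
F2 | step 6 | (2E)-3,7,7-trimethyl-6-oxonona-2,8-dien-1-yl acetate | CC(=O)OC/C=C(\C)CCC(=O)C(C)(C)C=C
F3 | step 6 | (2E,8E)-3,7,7-trimethyl-6,11-dioxododeca-2,8-dien-1-yl acetate | CC(=O)OC/C=C(\C)CCC(=O)C(C)(C)/C=C/CC(C)=O
F4 | step 6 | (2E,8E,10Z)-11-(tert-butyldimethylsilyloxy)-3,7,7-trimethyl-6-oxododeca-2,8,10-trien-1-yl acetate | CC(=O)OC/C=C(\C)CCC(=O)C(C)(C)/C=C/C=C(/C)O[Si](C)(C)C(C)(C)C
F5 | step 6 | (2E,8E,10Z)-11-(tert-butyldimethylsilyloxy)-1-hydroxy-3,7,7-trimethyldodeca-2,8,10-trien-6-one | OC/C=C(\C)CCC(=O)C(C)(C)/C=C/C=C(/C)O[Si](C)(C)C(C)(C)C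
F0 | step 17 | none | none
F6 | step 16 | (13R,14R)-3,14-dibromo-8α,15-epoxylabd-2-en-13-ol | CC1(C)C(Br)=CC[C@]2(C)[C@H]3CC[C@@](C)(O)[C@H](Br)CO[C@]3(C)CC[C@@H]12
A1 | alternative 1 | 3β-bromo-8α,15-epoxylabd-13(16)-en-14-one | CC1(C)[C@@H](Br)CC[C@]2(C)[C@H]3CCC(=C)C(=O)CO[C@]3(C)CC[C@@H]12
A2 | alternative 1 | 3β-bromo-15-diazo-8α-hydroxylabd-13(16)-en-14-one | CC1(C)[C@@H](Br)CC[C@]2(C)[C@@H](CCC(=C)C(=O)C=[N+]=[N-])[C@](C)(O)CC[C@@H]12
A3 | alternative 2 | methyl 3β-bromo-8α-hydroxy-13,14,15,16-tetranorlabdan-12-oate | CC1(C)[C@@H](Br)CC[C@]2(C)[C@@H](CC(=O)OC)[C@](C)(O)CC[C@@H]12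
A4 | alternative 2 | methyl (E)-3β-bromo-8-hydroxy-9,10-seco-13,14,15,16-tetranorlabda-9(11),10(20)-dien-12-oate (C3, C5 and C8 configured as in A3) | C=C1CC[C@H](Br)C(C)(C)[C@@H]1CC[C@@](C)(O)/C=C/C(=O)OC
A5 | alternative 3 | (11Z,13R,14S)-3β-bromo-8α,15:13,14-diepoxylabd-11-ene (11,12-didehydro target) | CC1(C)[C@@H](Br)CC[C@]2(C)[C@H]3/C=C\[C@@]4(C)O[C@H]4CO[C@]3(C)CC[C@@H]12
A6 | alternative 3 | 3β-bromo-8α-{[(2S,3R)-3-ethenyl-3-methyloxiran-2-yl]methoxy}-12,13,14,15,16-pentanorlabd-11-ene | CC1(C)[C@@H](Br)CC[C@]2(C)[C@@H](C=C)[C@](C)(OC[C@@H]3O[C@]3(C)C=C)CC[C@@H]12
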